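**Retrosynthetic overview**

- The target is reached by removing three benzyl ethers from a tri-O-benzyl bis-pyranone; both 4-hydroxy-2-pyranone rings of that compound are disconnected at C4–C5 and O1–C2 into a tetra(acid chloride) and two molecules of the trimethylsilyl enol ether of pentan-3-one.
- The strategy rests on this feature: each pyranone is a malonyl triad C2(=O)–C3–C4(OH), with C3 carrying the bridging CH2, joined to the O1–C6(Et)=C5(Me) enol unit of symmetric pentan-3-one. The heterocycles can therefore be grown on benzylic malonyl arms at C3 and C5 of the isobutyrylphloroglucinol benzene ring.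
- The malonyl arms come from a twofold reductive Knoevenagel alkylation of Meldrum's acid with a tri-O-benzyl dialdehyde, which goes back through Vilsmeier diformylation and Friedel–Crafts acylation to phloroglucinol.
- Ring order: the benzene ring is bought and fully substituted first; the two pyranone rings are closed together in one operation as the last ring-forming event, before deprotection.

Key step: step 8

Remark: the target has no stereocentre and is drawn as its 4-hydroxy-2-pyranone tautomer; silyl enol ether 13 is written as the Z isomer but would be used as the Z-rich E/Z mixture, since its geometry is erased in step 8.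

**Route**

Step 1
Reactants: 1 phloroglucinol; 2 isobutyryl chloride
Product: 3 phlorisobutyrophenone [2-methyl-1-(2,4,6-trihydroxyphenyl)propan-1-one]
Conditions: AlCl3 (4 equiv), PhNO2, 60 °C; then ice, aq. HCl
Reagents that add atoms: none
Why: Friedel–Crafts C-acylation of a ring with three equivalent C–H positions; any aryl ester formed should undergo Fries rearrangement under AlCl3, and the first acyl group deactivates the ring against a second acylation.

Step 2
Reactants: 3 phlorisobutyrophenone
Product: 5 3,5-diformylphlorisobutyrophenone [2,4,6-trihydroxy-5-(2-methylpropanoyl)benzene-1,3-dicarbaldehyde], via bis-iminium dichloride 4 (not isolated)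
Conditions: POCl3 (4 equiv), DMF (excess), EtOAc, 0 °C to rt; then H2O, 50 °C
Reagents that add atoms: N,N-dimethylformamide, CN(C)C=O; water, O
Why: Twofold Vilsmeier–Haack formylation; each of the two remaining ring C–H positions is ortho or para to all three hydroxyl groups and should still be attacked by the chloroiminium ion after the first substitution, and aqueous hydrolysis of the bis-iminium salt releases both aldehydes.

Step 3
Reactants: 5 3,5-diformylphlorisobutyrophenone
Product: 6 2,4,6-tris(benzyloxy)-5-(2-methylpropanoyl)benzene-1,3-dicarbaldehyde
Conditions: BnBr (4 equiv), K2CO3 (5 equiv), DMF, 60 °C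
Reagents that add atoms: benzyl bromide, BrCc1ccccc1
Why: Williamson etherification; the acidic, chelated phenols are fully ionised by carbonate in DMF, and because every ring carbon between the oxygens already carries an acyl group, alkylation should take place on oxygen.

Step 4
Reactants: 6 tri-O-benzyl dialdehyde; 7 Meldrum's acid (2.4 equiv)
Product: 9 bis(Meldrum's acid) adduct [5,5'-{[2,4,6-tris(benzyloxy)-5-(2-methylpropanoyl)-1,3-phenylene]bis(methylene)}bis(2,2-dimethyl-1,3-dioxane-4,6-dione)], via bis-arylidene Meldrum's acid adduct 8 (not isolated)
Conditions: diethyl 1,4-dihydro-2,6-dimethylpyridine-3,5-dicarboxylate (Hantzsch ester, 2.4 equiv), L-proline (20 mol %), EtOH/CH2Cl2, rt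
Reagents that add atoms: none
Why: Reductive Knoevenagel alkylation; amine-catalysed condensation gives the electron-poor arylidene Meldrum's acid, which accepts hydride from the dihydropyridine faster than it adds a second Meldrum's acid, while the hindered aryl ketone and the benzyl ethers are inert to this hydride donor.

Step 5
Reactants: 9 bis(Meldrum's acid) adduct
Product: 10 bis(malonic acid) [2,2'-{[2,4,6-tris(benzyloxy)-5-(2-methylpropanoyl)-1,3-phenylene]bis(methylene)}dimalonic acid]
Conditions: 1 M aq. HCl, THF, 45 °C
Reagents that add atoms: water, O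
Why: Acid-catalysed hydrolysis of the cyclic acylal with loss of acetone; the temperature is kept well below that at which benzylmalonic acids decarboxylate, and aryl benzyl ethers tolerate dilute aqueous acid.

Step 6
Reactants: 10 bis(malonic acid)
Product: 11 bis(malonyl dichloride) [tetra(acid chloride) of 10]
Conditions: (COCl)2 (6 equiv), DMF (cat.), CH2Cl2, 0 °C to rt; evaporate, use crude at once
Reagents that add atoms: oxalyl chloride, ClC(=O)C(Cl)=O
Why: Chloroiminium-catalysed conversion of carboxylic acids into acyl chlorides with only gaseous co-products, run without base or heat so that the ortho benzyl ethers are not attacked; any chlorocarbonyl ketene formed by loss of HCl would react in the same sense in step 8.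

Step 7
Reactants: 12 pentan-3-one
Product: 13 (Z)-3-(trimethylsilyloxy)pent-2-ene
Conditions: TMSCl, NaI, Et3N, MeCN, rt; pentane extraction, distillation
Reagents that add atoms: chlorotrimethylsilane, C[Si](C)(C)Cl
Why: Silyl enol ether formation by amine-mediated enolisation and O-silylation with iodotrimethylsilane generated in the flask; the symmetric ketone can give only one regioisomer.

Step 8
Reactants: 11 bis(malonyl dichloride); 13 (Z)-3-(trimethylsilyloxy)pent-2-ene (5 equiv)
Product: 15 tri-O-benzyl bis-pyranone [3,3'-{[2,4,6-tris(benzyloxy)-5-(2-methylpropanoyl)-1,3-phenylene]bis(methylene)}bis(6-ethyl-4-hydroxy-5-methyl-2H-pyran-2-one)], via bis-diketo acyl chloride 14 (not isolated)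
Conditions: Et2O, −78 °C to rt, 11 added slowly to excess 13; then dilute aq. HCl
Reagents that add atoms: none
Why: In each arm the nucleophilic C2 of the silyl enol ether C-acylates one C(=O)Cl of the malonyl unit (directly or after loss of HCl to the chlorocarbonyl ketene), chlorotrimethylsilane is expelled and the 3,5-dioxoacyl chloride 14 results, the new bond being C4–C5 of the future ring. The ethyl ketone of 14 enolises towards the doubly activated C5 and its oxygen attacks the remaining acyl chloride in a 6-exo-trig lactonisation that forms O1–C2; loss of HCl and tautomerisation at C3 then give the aromatic 4-hydroxy-2-pyranone, so both heterocycles are closed in the same mode in one operation. The closest known reaction type is the condensation of malonyl dichloride or 2-substituted malonyl dichlorides with ketone trimethylsilyl enol ethers to give 4-hydroxy-2-pyranones, used here twice on one molecule. No stereocentre is created: the four stereogenic carbons of 14 all become sp2 ring carbons and the E/Z identity of 13 is erased. The step needs C-acylation followed by intramolecular O-acylation inside one malonyl unit, not bridging of the two arms or intermolecular acylation; the fast six-membered closure of the tethered enol, the excess of 13 and the low temperature should secure this. The symmetric ketone allows only the 5-methyl-6-ethyl pattern, the benzyl ethers keep the flanking oxygens from lactonising, and the twisted isobutyryl ketone does not act as an enol nucleophile.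

Step 9
Reactants: 15 tri-O-benzyl bis-pyranone
Product: 16 target CNP0277086.0 [3,3'-{[2,4,6-trihydroxy-5-(2-methylpropanoyl)-1,3-phenylene]bis(methylene)}bis(6-ethyl-4-hydroxy-5-methyl-2H-pyran-2-one)]
Conditions: H2 (1 atm), 10% Pd/C, EtOAc/MeOH, rt
Reagents that add atoms: none
Why: Hydrogenolysis of the three aryl benzyl ethers under neutral conditions; the tetrasubstituted pyranone double bonds, the chelated aryl ketone and the CH2 bridges (C–C bonds only) should not be reduced at atmospheric pressure.

**Compound list**

1 | phloroglucinol | Oc1cc(O)cc(O)c1 | starting material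
2 | isobutyryl chloride | CC(C)C(Cl)=O | starting material
3 | phlorisobutyrophenone | CC(C)C(=O)c1c(O)cc(O)cc1O | intermediate
4 | bis(N,N-dimethyliminium) dichloride formed in the Vilsmeier reaction | CC(C)C(=O)c1c(O)c(C=[N+](C)C)c(O)c(C=[N+](C)C)c1O.[Cl-].[Cl-] | intermediate (not isolated)
5 | 3,5-diformylphlorisobutyrophenone | CC(C)C(=O)c1c(O)c(C=O)c(O)c(C=O)c1O | intermediate
6 | 2,4,6-tris(benzyloxy)-5-(2-methylpropanoyl)benzene-1,3-dicarbaldehyde | CC(C)C(=O)c1c(OCc2ccccc2)c(C=O)c(OCc2ccccc2)c(C=O)c1OCc1ccccc1 | intermediate
7 | Meldrum's acid (2,2-dimethyl-1,3-dioxane-4,6-dione) | CC1(C)OC(=O)CC(=O)O1 | starting material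
8 | bis(arylidene Meldrum's acid) condensation product of 6 | CC(C)C(=O)c1c(OCc2ccccc2)c(C=C2C(=O)OC(C)(C)OC2=O)c(OCc2ccccc2)c(C=C2C(=O)OC(C)(C)OC2=O)c1OCc1ccccc1 | intermediate (not isolated)
9 | bis(Meldrum's acid) adduct with both benzylic CH2 arms | CC(C)C(=O)c1c(OCc2ccccc2)c(CC2C(=O)OC(C)(C)OC2=O)c(OCc2ccccc2)c(CC2C(=O)OC(C)(C)OC2=O)c1OCc1ccccc1 | intermediate
10 | bis(malonic acid) | CC(C)C(=O)c1c(OCc2ccccc2)c(CC(C(=O)O)C(=O)O)c(OCc2ccccc2)c(CC(C(=O)O)C(=O)O)c1OCc1ccccc1 | intermediate
11 | bis(malonyl dichloride) | CC(C)C(=O)c1c(OCc2ccccc2)c(CC(C(Cl)=O)C(Cl)=O)c(OCc2ccccc2)c(CC(C(Cl)=O)C(Cl)=O)c1OCc1ccccc1 | intermediate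
12 | pentan-3-one | CCC(=O)CC | starting material
13 | (Z)-3-(trimethylsilyloxy)pent-2-ene | C/C=C(/CC)O[Si](C)(C)C | intermediate
14 | bis(3,5-dioxoacyl chloride) after C-acylation in both arms (mixture of stereoisomers) | CC(C)C(=O)c1c(OCc2ccccc2)c(CC(C(Cl)=O)C(=O)C(C)C(=O)CC)c(OCc2ccccc2)c(CC(C(Cl)=O)C(=O)C(C)C(=O)CC)c1OCc1ccccc1 | intermediate (not isolated)
15 | tri-O-benzyl bis-pyranone | CCc1oc(=O)c(Cc2c(OCc3ccccc3)c(Cc3c(O)c(C)c(CC)oc3=O)c(OCc3ccccc3)c(C(=O)C(C)C)c2OCc2ccccc2)c(O)c1C | intermediate
16 | CNP0277086.0 | CCc1oc(=O)c(Cc2c(O)c(Cc3c(O)c(C)c(CC)oc3=O)c(O)c(C(=O)C(C)C)c2O)c(O)c1C | target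

**Step count**

Total: 9 steps. Longest linear sequence: 8 steps (steps 1–6, 8 and 9, from phloroglucinol); step 7 is a one-step side branch.

**Steps most likely to fail**

Step 8. The twofold annulation could lose material in three ways: one enol ether or one intermediate could bridge the two malonyl arms (oligomer formation), the second arm could stop at the open-chain stage, or the crude acid chloride 11 could lose a benzyl group when an ortho ether oxygen attacks an acyl chloride. The fallback sets out from dialdehyde 6 and attaches the heterocycle preformed. Purchased malonyl dichloride and enol ether 13 (Et2O, −78 °C to rt) should give 6-ethyl-4-hydroxy-5-methyl-2H-pyran-2-one F1 by the same known annulation on a simple substrate. Dialdehyde 6, two equivalents of this pyranone and Hantzsch ester with L-proline (CH2Cl2, rt) should then condense at C3 of each pyranone to the bis(3-arylidenepyran-2,4-dione) F2 (E/Z mixture, not isolated), which is reduced in the flask by hydride transfer. This three-component reductive alkylation of cyclic 1,3-dicarbonyl compounds is known chemistry and comes back to the route at compound 15.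

Step 4. The condensation could stall after one arm because each formyl group sits between two benzyloxy groups, or Michael addition of a second Meldrum's acid to the arylidene could compete with hydride transfer. The fallback sets out from dialdehyde 6. Chemoselective reduction of the two aldehydes (NaBH4, THF/MeOH, −20 °C; the hindered isopropyl ketone should survive) would give 2,4,6-tris(benzyloxy)-3,5-bis(hydroxymethyl)phenyl isopropyl ketone F3. PBr3 (Et2O, 0 °C) would convert it into the bis(bromomethyl) compound F4, used crude. Alkylation of excess sodium di-tert-butyl malonate (NaH, THF, 0 °C to rt) would give the tetra-tert-butyl bis(malonate) F5, and CF3CO2H in CH2Cl2 (0 °C to rt) would cleave the four tert-butyl esters. The fallback comes back to the route at compound 10.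

Step 5. Under the aqueous acid needed to open the dioxanedione rings, the malonic acid units could decarboxylate, or the opening could remain incomplete. The fallback sets out from compound 9 and avoids warm aqueous acid. Refluxing 9 in tert-butanol should open each ring by alcoholysis with loss of acetone to give the bis(mono-tert-butyl hydrogen malonate) F6 (mixture of diastereomers). CF3CO2H in CH2Cl2 at 0 °C to rt would then remove the two tert-butyl groups under anhydrous conditions, and the fallback comes back to the route at compound 10.

**Further compounds**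

F1 | step 8 | 6-ethyl-4-hydroxy-5-methyl-2H-pyran-2-one | CCc1oc(=O)cc(O)c1C
F2 | step 8 | bis(3-arylidenepyran-2,4-dione) condensation intermediate from 6 and F1 (E/Z mixture) | CC(C)C(=O)c1c(OCc2ccccc2)c(C=C2C(=O)OC(CC)=C(C)C2=O)c(OCc2ccccc2)c(C=C2C(=O)OC(CC)=C(C)C2=O)c1OCc1ccccc1
F3 | step 4 | 2,4,6-tris(benzyloxy)-3,5-bis(hydroxymethyl)phenyl isopropyl ketone | CC(C)C(=O)c1c(OCc2ccccc2)c(CO)c(OCc2ccccc2)c(CO)c1OCc1ccccc1
F4 | step 4 | 2,4,6-tris(benzyloxy)-3,5-bis(bromomethyl)phenyl isopropyl ketone | CC(C)C(=O)c1c(OCc2ccccc2)c(CBr)c(OCc2ccccc2)c(CBr)c1OCc1ccccc1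
F5 | step 4 | tetra-tert-butyl bis(malonate) | CC(C)C(=O)c1c(OCc2ccccc2)c(CC(C(=O)OC(C)(C)C)C(=O)OC(C)(C)C)c(OCc2ccccc2)c(CC(C(=O)OC(C)(C)C)C(=O)OC(C)(C)C)c1OCc1ccccc1
F6 | step 5 | bis(mono-tert-butyl hydrogen malonate) | CC(C)C(=O)c1c(OCc2ccccc2)c(CC(C(=O)O)C(=O)OC(C)(C)C)c(OCc2ccccc2)c(CC(C(=O)O)C(=O)OC(C)(C)C)c1OCc1ccccc1
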